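**Retrosynthetic overview**

Carbocycle numbering used here: C1 = quaternary carbon (CH3 + long chain), C2 = CH(3-hydroxypropyl), C3 = ring carbon of the exocyclic enal, C4/C5 = CH2, C6 = C(OH)CH3.
Enabling feature: C1 sits between C6 (O-bearing) and, one atom further, C3 (sp2, a latent ketone). Without C2 the atoms C1–C6–C5–C4–C3 form a 2,2-disubstituted cyclopentane-1,3-dione that is mirror-symmetric about C1.
The C1–C3 bond of that cyclopentane (absent from the target) is made on purpose: desymmetrizing reduction of the dione fixes quaternary C1, and the bond is then cleaved when C1 shifts from C3 to C2 (semipinacol ring enlargement, five to six), which forms C1–C2 with inversion at C2.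
Later disconnections: Z-enal from the C3 ketone via a gem-dibromoalkene (methyl, then formyl); C6 carbinol from ketone + methyl nucleophile; side chain from an E-enal + alkenylzinc made from (S)-citronellal.
Ring order: cyclopentane (commercial dione) first, then the only ring of the target by ring enlargement.

Key step: step 9

Assumption: the SMILES is read as an iridal-type seco-triterpenoid with C1 (S), C2 (R), C6 (S), a Z enal (CHO cis to C2) and an (S,E,E) side chain; all starting materials and reagents named are taken as commercial.

**Route**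

Step 1
Reactants: 1 2-methylcyclopentane-1,3-dione; 2 acrylonitrile
Product: 3 3-(1-methyl-2,5-dioxocyclopentyl)propanenitrile
Conditions: Et3N (cat), MeCN, 60 °C
Reagents that add atoms: none
Why: Base-catalysed Michael addition of the acidic 2-methyl-1,3-dione gives the C-alkylated quaternary carbon (future C1), still achiral because its two carbonyl arms are enantiotopic.

Step 2
Reactants: 3 3-(1-methyl-2,5-dioxocyclopentyl)propanenitrile
Product: 4 3-[(1R,2R)-2-hydroxy-1-methyl-5-oxocyclopentyl]propanenitrile
Conditions: (S)-2-methyl-CBS-oxazaborolidine (20 mol %), catecholborane, PhNEt2, toluene, −60 °C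
Reagents that add atoms: none
Why: Corey–Bakshi–Shibata reduction desymmetrizes the dione, since the (S)-catalyst should form the (R)-carbinol and reduce only the carbonyl whose reacting face is the methyl face (anti to the larger cyanoethyl arm), which fixes quaternary C1 and puts the hydroxyl cis to the cyanoethyl chain.

Step 3
Reactants: 4 hydroxy ketone
Product: 5 3-[(1R,2R)-1-methyl-5-oxo-2-(triethylsilyloxy)cyclopentyl]propanenitrile
Conditions: Et3SiCl, imidazole, DMF, 0 → 23 °C
Reagents that add atoms: triethylsilyl chloride, CC[Si](Cl)(CC)CC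
Why: Silyl ether formation protects the β-hydroxy ketone against retro-aldol opening under the basic conditions that follow and touches no stereocenter.

Step 4
Reactants: 6 tetrahydrofuran
Product: 7 tert-butyl(4-iodobutoxy)diphenylsilane
Conditions: t-BuPh2SiCl, NaI, MeCN, 60 °C
Reagents that add atoms: tert-butyldiphenylsilyl chloride, CC(C)(C)[Si](Cl)(c1ccccc1)c1ccccc1; sodium iodide, [Na+].[I-]
Why: The iodosilane formed in the flask cleaves the cyclic ether (silyl-iodide ether cleavage) to the ω-iodo silyl ether.

Step 5
Reactants: 7 tert-butyl(4-iodobutoxy)diphenylsilane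
Product: 8 [4-(tert-butyldiphenylsilyloxy)butyl]triphenylphosphonium iodide
Conditions: PPh3, MeCN, 80 °C
Reagents that add atoms: triphenylphosphine, c1ccc(cc1)P(c1ccccc1)c1ccccc1
Why: SN2 quaternization of triphenylphosphine by the primary iodide gives the Wittig salt.

Step 6
Reactants: 5 silyloxy ketone; 8 phosphonium iodide
Product: 10 Z-butylidene cyclopentane (chain syn to the quaternary carbon), via phosphorus ylide 9 (not isolated)
Conditions: 8, KN(SiMe3)2, toluene, 0 °C; then 5, 80 °C
Reagents that add atoms: none
Why: Wittig olefination with the non-stabilized ylide should place the new chain cis to the quaternary α-carbon (kinetic Z selectivity, as in the ethylidenation of 17-keto steroids), and this geometry later defines C2.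

Step 7
Reactants: 10 Z-alkene
Product: 11 diol (tertiary and secondary hydroxyl both on the face of the ring methyl)
Conditions: OsO4 (5 mol %), N-methylmorpholine N-oxide, t-BuOH/THF/H2O, 23 °C
Reagents that add atoms: N-methylmorpholine N-oxide, C[N+]1([O-])CCOCC1; water, O
Why: OsO4-catalysed syn-dihydroxylation should occur on the alkene face anti to the cyanoethyl chain and the silyloxy group, so the secondary carbinol carbon (future C2) gets the configuration that inversion in step 9 turns into that of the target.

Step 8
Reactants: 11 diol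
Product: 12 secondary methanesulfonate of 11
Conditions: MeSO2Cl, Et3N, CH2Cl2, −20 °C
Reagents that add atoms: methanesulfonyl chloride, CS(Cl)(=O)=O
Why: Selective sulfonylation of the secondary hydroxyl next to the unreactive tertiary one installs the leaving group on the future C2.

Step 9
Reactants: 12 hydroxy mesylate
Product: 13 3-[(1S,2S,6R)-2-[3-(tert-butyldiphenylsilyloxy)propyl]-1-methyl-3-oxo-6-(triethylsilyloxy)cyclohexyl]propanenitrile
Conditions: Et3Al (3 equiv), CH2Cl2, −78 → −20 °C
Reagents that add atoms: none
Why: Et3Al forms the aluminium alkoxide of the tertiary carbinol and, as a Lewis acid, pulls on the neighbouring mesylate, so the ring bond C1–C3 that stands anti-periplanar to C–OMs shifts to C2 while the alkoxide carbon becomes the C3 ketone (semipinacol 1,2-shift). The closest known type is the organoaluminium-promoted pinacol-type rearrangement of β-mesyloxy alcohols, with the D-homoannulation of 17-hydroxy-20-sulfonyloxy steroids as the ring-size analogue. The six-membered ring closes by ring enlargement of the cyclopentane: the C1–C2 bond forms through a bridged three-centre 1,2-shift as the temporary C1–C3 bond breaks. C2 is set by inversion at the mesylate carbon, whose configuration comes from the Z alkene and the face of dihydroxylation, and C1 migrates with retention, carrying the configuration fixed in step 2. The step needs C1 to migrate instead of the ring CH2 (C4) and to outrun epoxide closure; the quaternary alkyl carbon has the higher migratory aptitude, and in the O–Al···OMs chelate the rotamer that turns the mesylate away from crowded C1 places C1 anti to the leaving group.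

Step 10
Reactants: 13 ring-enlarged ketone
Product: 14 gem-dibromomethylidene cyclohexane
Conditions: CBr4, PPh3, toluene, 100 °C
Reagents that add atoms: carbon tetrabromide, BrC(Br)(Br)Br
Why: Corey–Fuchs-type dibromo-olefination (Wittig reaction of Ph3P=CBr2) converts the C3 ketone into the dibromoalkene without strong base, so the α-stereocenter C2 should not epimerize.

Step 11
Reactants: 14 gem-dibromoalkene
Product: 15 Z-(1-bromoethylidene) compound (bromine syn to C2, methyl syn to the ring CH2)
Conditions: MeZnCl (1.2 equiv), PdCl2[(2-Ph2PC6H4)2O] (5 mol %), THF, 0 → 23 °C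
Reagents that add atoms: methylzinc chloride, C[Zn]Cl
Why: Negishi cross-coupling in which oxidative addition should take the less hindered C–Br bond (syn to C4, away from C2 with its axial chain and from quaternary C1), so methyl enters trans to C2 and the remaining bromine sits where the formyl group must end.

Step 12
Reactants: 15 bromoalkene silyl ether
Product: 16 secondary alcohol at C6
Conditions: HF·pyridine, pyridine, THF, 0 °C
Reagents that add atoms: none
Why: Fluoride-mediated cleavage removes the secondary triethylsilyl ether, which is far more labile than the primary tert-butyldiphenylsilyl ether.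

Step 13
Reactants: 16 alcohol
Product: 17 C6 ketone
Conditions: Dess–Martin periodinane, NaHCO3, CH2Cl2, 23 °C
Reagents that add atoms: none
Why: Dess–Martin oxidation gives the ring ketone under neutral conditions that leave the vinyl bromide and nitrile alone.

Step 14
Reactants: 17 ketone
Product: 18 tertiary methyl carbinol (hydroxyl cis to the C1 methyl)
Conditions: MeMgBr, CeCl3, THF, −78 °C
Reagents that add atoms: methylmagnesium bromide, C[Mg]Br
Why: Organocerium 1,2-addition in which allylic 1,3-strain from the tetrasubstituted bromoalkene holds the C2 chain axial, this 1,3-diaxial group blocks axial attack, and equatorial attack gives the axial hydroxyl cis to the C1 methyl (the C6 configuration of the target), the nitrile being much slower at this temperature.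

Step 15
Reactants: 18 hydroxy nitrile
Product: 20 aldehyde (3-oxopropyl chain on C1), via aluminium aldimine 19 (not isolated)
Conditions: i-Bu2AlH (2.2 equiv), CH2Cl2, −78 °C; then aqueous Rochelle salt
Reagents that add atoms: water, O
Why: Partial reduction of the nitrile by the aluminium hydride stops at the N-aluminio aldimine, which is hydrolysed to the aldehyde on work-up.

Step 16
Reactants: 20 aldehyde
Product: 21 E-2-methyl-2-enal
Conditions: Ph3P=C(CH3)CHO, toluene, 90 °C
Reagents that add atoms: 2-(triphenylphosphoranylidene)propanal, CC(C=O)=P(c1ccccc1)(c1ccccc1)c1ccccc1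
Why: Wittig olefination with the stabilized ylide should give the E trisubstituted enal of the side chain.

Step 17
Reactants: 22 (S)-citronellal
Product: 24 (3S)-3,7-dimethyloct-6-en-1-yne, via alkenyl nonaflate 23 (not isolated)
Conditions: C4F9SO2F, phosphazene base P2-Et (2.2 equiv), DMF, −30 → 20 °C
Reagents that add atoms: none
Why: One-pot O-nonaflation of the aldehyde enolate and base-induced elimination of the alkenyl nonaflate gives the terminal alkyne, the β-stereocenter coming unchanged from the chiral pool.

Step 18
Reactants: 21 enal; 24 alkyne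
Product: 27 bromoalkene with complete side chain and (S)-allylic alcohol, via alkenylborane 25 (not isolated), via alkenylzinc 26 (not isolated)
Conditions: 24, Cy2BH, toluene, 0 → 23 °C; Me2Zn, −78 °C; (2S)-(−)-3-exo-(morpholino)isoborneol (10 mol %); then 21 (pre-treated with Me2Zn), −20 → 0 °C
Reagents that add atoms: none
Why: Alkyne hydroboration, boron-to-zinc transmetalation and amino-alcohol-catalysed 1,2-addition of the E-alkenylzinc to the enal, the chiral zinc aminoalkoxide directing attack to the aldehyde face that gives the (S)-carbinol (same sense as the (S)-alcohols this ligand gives in dialkylzinc additions).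

Step 19
Reactants: 27 vinyl bromide diol
Product: 29 O-tert-butyldiphenylsilyl ether of the target, via trilithio vinyllithium 28 (not isolated)
Conditions: MeLi (2.1 equiv), THF, −78 °C; t-BuLi (2.2 equiv), −78 °C; DMF, −78 → 0 °C; H2O
Reagents that add atoms: N,N-dimethylformamide, CN(C)C=O
Why: After deprotonation of the two hydroxyls, bromine–lithium exchange with retention of alkene geometry and formylation of the vinyllithium by DMF place the aldehyde cis to C2.

Step 20
Reactants: 29 silyl ether
Product: 30 target CNP0323596.2
Conditions: Bu4NF, AcOH (1:1), THF, 0 → 23 °C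
Reagents that add atoms: none
Why: Fluoride-mediated desilylation buffered with acetic acid should free the primary alcohol without epimerizing the γ-position of the enal or ionizing the doubly allylic alcohol.

**Compound list**

1 | 2-methylcyclopentane-1,3-dione | CC1C(=O)CCC1=O | starting material
2 | acrylonitrile | C=CC#N | starting material
3 | 3-(1-methyl-2,5-dioxocyclopentyl)propanenitrile | N#CCCC1(C)C(=O)CCC1=O | intermediate
4 | 3-[(1R,2R)-2-hydroxy-1-methyl-5-oxocyclopentyl]propanenitrile (OH cis to the cyanoethyl chain) | N#CCC[C@@]1(C)C(=O)CC[C@H]1O | intermediate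
5 | 3-[(1R,2R)-1-methyl-5-oxo-2-(triethylsilyloxy)cyclopentyl]propanenitrile | N#CCC[C@@]1(C)C(=O)CC[C@H]1O[Si](CC)(CC)CC | intermediate
6 | tetrahydrofuran (oxolane) | C1CCOC1 | starting material
7 | tert-butyl(4-iodobutoxy)diphenylsilane | ICCCCO[Si](c1ccccc1)(c1ccccc1)C(C)(C)C | intermediate
8 | [4-(tert-butyldiphenylsilyloxy)butyl]triphenylphosphonium iodide | [I-].CC(C)(C)[Si](OCCCC[P+](c1ccccc1)(c1ccccc1)c1ccccc1)(c1ccccc1)c1ccccc1 | intermediate
9 | [4-(tert-butyldiphenylsilyloxy)butylidene]triphenylphosphorane (ylide, not isolated) | CC(C)(C)[Si](OCCCC=P(c1ccccc1)(c1ccccc1)c1ccccc1)(c1ccccc1)c1ccccc1 | intermediate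
10 | 3-[(1S,2R,5Z)-5-[4-(tert-butyldiphenylsilyloxy)butylidene]-1-methyl-2-(triethylsilyloxy)cyclopentyl]propanenitrile (chain syn to the quaternary carbon) | N#CCC[C@@]1(C)/C(=C\CCCO[Si](c2ccccc2)(c2ccccc2)C(C)(C)C)CC[C@H]1O[Si](CC)(CC)CC | intermediate
11 | 3-[(1R,2R,5R)-5-[(1S)-4-(tert-butyldiphenylsilyloxy)-1-hydroxybutyl]-5-hydroxy-1-methyl-2-(triethylsilyloxy)cyclopentyl]propanenitrile (both new OH on the face of the ring methyl) | N#CCC[C@@]1(C)[C@@](O)([C@@H](O)CCCO[Si](c2ccccc2)(c2ccccc2)C(C)(C)C)CC[C@H]1O[Si](CC)(CC)CC | intermediate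
12 | secondary methanesulfonate of 11 (tertiary OH free) | N#CCC[C@@]1(C)[C@@](O)([C@@H](OS(C)(=O)=O)CCCO[Si](c2ccccc2)(c2ccccc2)C(C)(C)C)CC[C@H]1O[Si](CC)(CC)CC | intermediate
13 | 3-[(1S,2S,6R)-2-[3-(tert-butyldiphenylsilyloxy)propyl]-1-methyl-3-oxo-6-(triethylsilyloxy)cyclohexyl]propanenitrile | N#CCC[C@@]1(C)[C@H](CCCO[Si](c2ccccc2)(c2ccccc2)C(C)(C)C)C(=O)CC[C@H]1O[Si](CC)(CC)CC | intermediate
14 | 3-(dibromomethylidene) analogue of 13 (C3=CBr2) | N#CCC[C@@]1(C)[C@H](CCCO[Si](c2ccccc2)(c2ccccc2)C(C)(C)C)C(=C(Br)Br)CC[C@H]1O[Si](CC)(CC)CC | intermediate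
15 | 3-[(Z)-1-bromoethylidene] analogue (Br syn to C2, CH3 syn to C4) | N#CCC[C@@]1(C)[C@H](CCCO[Si](c2ccccc2)(c2ccccc2)C(C)(C)C)/C(=C(/C)Br)CC[C@H]1O[Si](CC)(CC)CC | intermediate
16 | C6 secondary alcohol of 15 (triethylsilyl group removed, OH cis to the cyanoethyl chain) | N#CCC[C@@]1(C)[C@H](CCCO[Si](c2ccccc2)(c2ccccc2)C(C)(C)C)/C(=C(/C)Br)CC[C@H]1O | intermediate
17 | C6 ketone | N#CCC[C@@]1(C)[C@H](CCCO[Si](c2ccccc2)(c2ccccc2)C(C)(C)C)/C(=C(/C)Br)CCC1=O | intermediate
18 | C6 tertiary methyl carbinol (OH cis to the C1 methyl, trans to the cyanoethyl chain) | N#CCC[C@@]1(C)[C@H](CCCO[Si](c2ccccc2)(c2ccccc2)C(C)(C)C)/C(=C(/C)Br)CC[C@]1(C)O | intermediate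
19 | N-(diisobutylaluminio) aldimine of 18 with O-aluminated carbinol (not isolated) | CC(C)C[Al](CC(C)C)N=CCC[C@@]1(C)[C@H](CCCO[Si](c2ccccc2)(c2ccccc2)C(C)(C)C)/C(=C(/C)Br)CC[C@]1(C)O[Al](CC(C)C)CC(C)C | intermediate
20 | aldehyde (3-oxopropyl on C1) | O=CCC[C@@]1(C)[C@H](CCCO[Si](c2ccccc2)(c2ccccc2)C(C)(C)C)/C(=C(/C)Br)CC[C@]1(C)O | intermediate
21 | (E)-2-methylpent-2-enal chain on C1 | O=C/C(C)=C/CC[C@@]1(C)[C@H](CCCO[Si](c2ccccc2)(c2ccccc2)C(C)(C)C)/C(=C(/C)Br)CC[C@]1(C)O | intermediate
22 | (S)-citronellal, (3S)-3,7-dimethyloct-6-enal | CC(C)=CCC[C@H](C)CC=O | starting material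
23 | (3S)-3,7-dimethylocta-1,6-dien-1-yl nonafluorobutanesulfonate (E/Z mixture, not isolated) | CC(C)=CCC[C@H](C)C=COS(=O)(=O)C(F)(F)C(F)(F)C(F)(F)C(F)(F)F | intermediate
24 | (3S)-3,7-dimethyloct-6-en-1-yne | CC(C)=CCC[C@H](C)C#C | intermediate
25 | dicyclohexyl[(1E,3S)-3,7-dimethylocta-1,6-dien-1-yl]borane (not isolated) | CC(C)=CCC[C@H](C)/C=C/B(C1CCCCC1)C1CCCCC1 | intermediate
26 | [(1E,3S)-3,7-dimethylocta-1,6-dien-1-yl](methyl)zinc (not isolated) | CC(C)=CCC[C@H](C)/C=C/[Zn]C | intermediate
27 | vinyl bromide with complete side chain, (S)-allylic alcohol, both alkenes E | CC(C)=CCC[C@H](C)/C=C/[C@H](O)/C(C)=C/CC[C@@]1(C)[C@H](CCCO[Si](c2ccccc2)(c2ccccc2)C(C)(C)C)/C(=C(/C)Br)CC[C@]1(C)O | intermediate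
28 | dilithium dialkoxide vinyllithium from 27 (not isolated) | CC(C)=CCC[C@H](C)/C=C/[C@H](O[Li])/C(C)=C/CC[C@@]1(C)[C@H](CCCO[Si](c2ccccc2)(c2ccccc2)C(C)(C)C)/C(=C(/C)[Li])CC[C@]1(C)O[Li] | intermediate
29 | primary O-tert-butyldiphenylsilyl ether of the target | CC(C)=CCC[C@H](C)/C=C/[C@H](O)/C(C)=C/CC[C@@]1(C)[C@H](CCCO[Si](c2ccccc2)(c2ccccc2)C(C)(C)C)/C(=C(/C)C=O)CC[C@]1(C)O | intermediate
30 | CNP0323596.2 (C1 S, C2 R, C6 S; Z ring enal; (S)-allylic alcohol) | CC(C)=CCC[C@H](C)/C=C/[C@H](O)/C(C)=C/CC[C@@]1(C)[C@H](CCCO)/C(=C(/C)C=O)CC[C@]1(C)O | target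

**Step count and risks**

Total step count: 20. Longest linear sequence: 17 steps (1–3, 6–16, 18–20, from compound 1 to compound 30).

Steps most likely to fail:

1. Step 9 (key step). The ring CH2 (C4) may migrate instead of C1, the alkoxide may close onto the mesylate carbon to give an epoxide, or the mesylate may ionize before migration and erode the configuration at C2. Fallback (halohydrin ring enlargement): setting out from alkene 10, N-bromosuccinimide in aqueous acetone should add bromine from the open methyl face and water at the tertiary carbon to give the bromohydrin F1, which carries bromine where 12 carries the mesylate. Its bromomagnesium alkoxide (i-PrMgBr, benzene, 60 °C) should rearrange with the same anti migration of C1, and the route is rejoined at ketone 13.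

2. Step 11. Discrimination between the two C–Br bonds may be poor, because both are flanked in the alkene plane by an equatorial ring hydrogen; this would give a mixture of geometric isomers or double methylation. Fallback (reverse the order and use strain release instead of steric approach): setting out from dibromide 14, t-BuLi in THF/Et2O/pentane at −110 °C should exchange the more crowded bromine (syn to C2), and Me3SnCl traps the carbenoid as the bromo stannane F2. The single remaining bromine is methylated (MeZnCl, Pd(PPh3)4) to the methyl stannane F3, and bromodestannylation with N-bromosuccinimide (retention) rejoins the route at vinyl bromide 15.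

3. Step 2. The catalyst may not distinguish the methyl from the cyanoethyl arm well enough (the diastereoselectivity of this reduction becomes the enantiomeric purity of C1), and over-reduction to the diol may occur. Fallback (resolution instead of asymmetric catalysis): setting out from dione 3, NaBH4 at −20 °C gives the racemic cis-hydroxy ketone, that is 4 together with its enantiomer F4. Burkholderia cepacia lipase with vinyl acetate should acylate the (R)-carbinol to the acetate F5, which is separated from unreacted F4 and cleaved with K2CO3 in MeOH, rejoining the route at 4.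

Further compounds
F1 | step 9 | bromohydrin of 10 (Br on the former alkene CH carbon, on the methyl face; tertiary OH on the opposite face) | N#CCC[C@@]1(C)[C@](O)([C@@H](Br)CCCO[Si](c2ccccc2)(c2ccccc2)C(C)(C)C)CC[C@H]1O[Si](CC)(CC)CC
F2 | step 11 | bromo(trimethylstannyl)methylidene compound (SnMe3 syn to C2, Br syn to C4) | N#CCC[C@@]1(C)[C@H](CCCO[Si](c2ccccc2)(c2ccccc2)C(C)(C)C)/C(=C(/Br)[Sn](C)(C)C)CC[C@H]1O[Si](CC)(CC)CC
F3 | step 11 | 1-(trimethylstannyl)ethylidene compound (SnMe3 syn to C2, CH3 syn to C4) | N#CCC[C@@]1(C)[C@H](CCCO[Si](c2ccccc2)(c2ccccc2)C(C)(C)C)/C(=C(/C)[Sn](C)(C)C)CC[C@H]1O[Si](CC)(CC)CC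
F4 | step 2 | 3-[(1S,2S)-2-hydroxy-1-methyl-5-oxocyclopentyl]propanenitrile (enantiomer of 4) | N#CCC[C@]1(C)C(=O)CC[C@@H]1O
F5 | step 2 | acetate of 4 | N#CCC[C@@]1(C)C(=O)CC[C@H]1OC(C)=O
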